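**Retrosynthetic overview**

- The strategy rests on the pyranone ring: C4 (the carbonyl carbon) and C3 (the methoxy-bearing carbon) are adjacent and both carry oxygen, which is an acyloin pattern. The C3–C4 bond is therefore cut with reversed polarity: C4 is the acyl anion of an A-ring aldehyde and C3 is the ketone carbonyl of a tethered α-keto ester.
- The target is reached from the racemic 3-hydroxy-4-oxochromane-3-carboxylate by loss of the ester carbon, dehydrogenation to the flavonol, 3-O-methylation and chelation-controlled 5-O-demethylation.
- The benzoin precursor is made by forming the O1–C2 ether: 2-hydroxy-3,4,6-trimethoxybenzaldehyde (formylation and ortho-demethylation of 1,2,3,5-tetramethoxybenzene) is O-alkylated with a 3-chloro-3-aryl-2-oxopropanoate, itself obtained in one operation by Darzens condensation of 2-methoxybenzaldehyde.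
- The ester is tert-butyl, so that it leaves under acid as isobutene and CO2 (base would open the dihydroflavonol) and so that it cannot lactonise with aldol by-products.
- Ring order: the A and B rings are bought as arenes; the pyranone ring is the only ring formed, in step 5.

Key step: step 5

Remark: the target is a planar flavone without a stereocentre, so no stereocontrol is needed; all sp3 intermediates are racemic and their stereocentres are erased by step 7. tert-Butyl dichloroacetate is taken as a catalogue reagent.

**Route**

Step 1
Reactants: 1 1,2,3,5-tetramethoxybenzene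
Product: 3 2,3,4,6-tetramethoxybenzaldehyde, via Vilsmeier iminium chloride 2 (not isolated)
Conditions: POCl3 (1.2 equiv), DMF, 0 → 60 °C; then ice–water
Reagents that add atoms: N,N-dimethylformamide, CN(C)C=O; water, O
Why: Vilsmeier–Haack formylation; the two free ring positions of 1 are equivalent and each is ortho/para to three methoxy groups, so one iminium salt should form and hydrolyse to a single aldehyde.

Step 2
Reactants: 3 2,3,4,6-tetramethoxybenzaldehyde
Product: 4 2-hydroxy-3,4,6-trimethoxybenzaldehyde
Conditions: BCl3 (1.1 equiv), CH2Cl2, −78 → 0 °C; then H2O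
Reagents that add atoms: none
Why: Chelation-controlled Lewis-acid ether cleavage; boron bound to the carbonyl and an ortho methoxy oxygen lets chloride remove that methyl, and the C2 methoxy, buttressed by the C3 methoxy and twisted out of the ring plane, should be cleaved in preference to the C6 methoxy, as is usual for 2,3,4,6-tetraoxygenated aryl carbonyl compounds.

Step 3
Reactants: 5 2-methoxybenzaldehyde; 6 tert-butyl dichloroacetate
Product: 8 tert-butyl 3-chloro-3-(2-methoxyphenyl)-2-oxopropanoate (racemic), via chloro-epoxide 7 (not isolated)
Conditions: KOt-Bu, THF, −40 → 0 °C; crude epoxide then warmed in toluene, 60 °C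
Reagents that add atoms: none
Why: Darzens condensation of the non-enolisable aldehyde with the dichloroacetate enolate gives the α-chloroglycidate, whose benzylic C–O bond (stabilised by the o-anisyl group) opens with 1,2-transfer of chloride to give the β-chloro α-keto ester; the stereocentre is racemic and of no consequence.

Step 4
Reactants: 4 2-hydroxy-3,4,6-trimethoxybenzaldehyde; 8 tert-butyl 3-chloro-3-(2-methoxyphenyl)-2-oxopropanoate
Product: 9 tert-butyl 3-(2-formyl-3,5,6-trimethoxyphenoxy)-3-(2-methoxyphenyl)-2-oxopropanoate (racemic)
Conditions: K2CO3 (1.2 equiv), KI (cat.), MeCN, rt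
Reagents that add atoms: none
Why: Williamson ether synthesis; the phenoxide displaces a benzylic chloride that is strongly activated by the adjacent keto group (iodide catalysis), and mild carbonate at room temperature together with the bulky tert-butyl ester should hold back follow-up aldol chemistry of Rap–Stoermer type; the new stereocentre is racemic.

Step 5
Reactants: 9 tert-butyl 3-(2-formyl-3,5,6-trimethoxyphenoxy)-3-(2-methoxyphenyl)-2-oxopropanoate
Product: 10 tert-butyl 3-hydroxy-5,7,8-trimethoxy-2-(2-methoxyphenyl)-4-oxochromane-3-carboxylate (racemic)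
Conditions: 2-(pentafluorophenyl)-6,7-dihydro-5H-pyrrolo[2,1-c][1,2,4]triazolium BF4 (20 mol%), i-Pr2NEt (20 mol%), toluene, 4 Å MS, Ar, rt → 40 °C
Reagents that add atoms: none
Why: The triazolylidene adds to the aryl aldehyde of 9 and proton transfer gives the Breslow intermediate, whose nucleophilic carbon (the future C4) attacks the ketone carbonyl of the tethered α-keto ester; collapse of the adduct releases the carbene and leaves the C4 ketone and the C3 tertiary alcohol. The closest known reactions are the carbene-catalysed intramolecular crossed aldehyde–ketone benzoin of 2-(2-oxoalkoxy)benzaldehydes to 3-hydroxychroman-4-ones and the crossed benzoin of aldehydes with α-keto esters. The pyranone ring closes in 6-exo-trig mode. C3 is the new stereocentre; its configuration relative to C2 (which equilibrates in 9 by enolisation) is governed only by the substrate, with the 2-aryl group expected pseudo-equatorial in a chair-like transition state, and no control is needed because C2 and C3 both become sp2 by step 7. The step needs chemoselectivity for acyl-anion formation at the aldehyde and addition to the ketone: only the aldehyde can form a Breslow intermediate, the keto ester carbonyl is the most electrophilic acceptor and is placed for six-membered closure, the 2,6-disubstituted aldehyde resists homo-benzoin, and the weak amine base at low loading together with the non-lactonising tert-butyl ester should keep the competing enolate aldol onto the aldehyde reversible.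

Step 6
Reactants: 10 tert-butyl 3-hydroxy-5,7,8-trimethoxy-2-(2-methoxyphenyl)-4-oxochromane-3-carboxylate
Product: 12 3-hydroxy-5,7,8-trimethoxy-2-(2-methoxyphenyl)chroman-4-one (racemic, 2,3-trans expected), via β-keto acid 11 (not isolated)
Conditions: TsOH·H2O (0.2 equiv), toluene, 90 °C
Reagents that add atoms: none
Why: Acid-catalysed E1 loss of isobutene from the tert-butyl ester gives the β-keto acid, which decarboxylates through the six-membered cyclic transition state to the C3–C4 enediol and tautomerises to the aryl-conjugated 4-ketone; acid avoids the base-induced retro-oxa-Michael opening of the pyranone, and the C3 configuration, set under thermodynamic control, is erased in step 7.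

Step 7
Reactants: 12 3-hydroxy-5,7,8-trimethoxy-2-(2-methoxyphenyl)chroman-4-one
Product: 13 3-hydroxy-5,7,8-trimethoxy-2-(2-methoxyphenyl)-4H-chromen-4-one
Conditions: I2 (10 mol%), DMSO, 100 °C
Reagents that add atoms: none
Why: Iodine-catalysed dehydrogenation in DMSO, as used for flavanones and dihydroflavonols; the enol is iodinated at C3, loss of HI gives the 3,4-dione, which tautomerises through the acidic benzylic C2–H to the aromatic 3-hydroxy-γ-pyrone, and DMSO reoxidises HI.

Step 8
Reactants: 13 3-hydroxy-5,7,8-trimethoxy-2-(2-methoxyphenyl)-4H-chromen-4-one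
Product: 14 3,5,7,8-tetramethoxy-2-(2-methoxyphenyl)-4H-chromen-4-one
Conditions: MeI (1.5 equiv), K2CO3, acetone, reflux
Reagents that add atoms: iodomethane, CI
Why: Williamson O-methylation of the acidic enolic 3-OH, the only free hydroxyl in 13.

Step 9
Reactants: 14 3,5,7,8-tetramethoxy-2-(2-methoxyphenyl)-4H-chromen-4-one
Product: 15 5-hydroxy-3,7,8-trimethoxy-2-(2-methoxyphenyl)-4H-chromen-4-one (5-hydroxy-3,7,8,2'-tetramethoxyflavone)
Conditions: BCl3 (1.2 equiv), CH2Cl2, −78 → 0 °C; then H2O
Reagents that add atoms: none
Why: Chelation-controlled Lewis-acid demethylation; boron bound to C4=O and the peri 5-methoxy oxygen forms a six-membered chelate from which chloride removes the methyl, whereas the 3-methoxy group would need a less favourable five-membered chelate and the 7-, 8- and 2'-methoxy groups cannot chelate.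

**Compound list**

1 | 1,2,3,5-tetramethoxybenzene | COc1cc(OC)c(OC)c(OC)c1 | starting material
2 | N,N-dimethyl-(2,3,4,6-tetramethoxybenzylidene)iminium chloride (counter-ion drawn as chloride) | COc1cc(OC)c(OC)c(OC)c1C=[N+](C)C.[Cl-] | intermediate (not isolated)
3 | 2,3,4,6-tetramethoxybenzaldehyde | COc1cc(OC)c(OC)c(OC)c1C=O | intermediate
4 | 2-hydroxy-3,4,6-trimethoxybenzaldehyde | COc1cc(OC)c(OC)c(O)c1C=O | intermediate
5 | 2-methoxybenzaldehyde | COc1ccccc1C=O | starting material
6 | tert-butyl dichloroacetate | CC(C)(C)OC(=O)C(Cl)Cl | starting material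
7 | tert-butyl 2-chloro-3-(2-methoxyphenyl)oxirane-2-carboxylate (racemic diastereomers, one drawn) | CC(C)(C)OC(=O)[C@@]1(Cl)O[C@H]1c1ccccc1OC | intermediate (not isolated)
8 | tert-butyl 3-chloro-3-(2-methoxyphenyl)-2-oxopropanoate (racemic, one enantiomer drawn) | CC(C)(C)OC(=O)C(=O)[C@H](Cl)c1ccccc1OC | intermediate
9 | tert-butyl 3-(2-formyl-3,5,6-trimethoxyphenoxy)-3-(2-methoxyphenyl)-2-oxopropanoate (racemic, one enantiomer drawn) | CC(C)(C)OC(=O)C(=O)[C@H](Oc1c(OC)c(OC)cc(OC)c1C=O)c1ccccc1OC | intermediate
10 | tert-butyl 3-hydroxy-5,7,8-trimethoxy-2-(2-methoxyphenyl)-4-oxochromane-3-carboxylate (racemic, relative configuration not controlled, one diastereomer drawn) | CC(C)(C)OC(=O)[C@]1(O)C(=O)c2c(OC)cc(OC)c(OC)c2O[C@@H]1c1ccccc1OC | intermediate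
11 | 3-hydroxy-5,7,8-trimethoxy-2-(2-methoxyphenyl)-4-oxochromane-3-carboxylic acid (racemic, one diastereomer drawn) | OC(=O)[C@]1(O)C(=O)c2c(OC)cc(OC)c(OC)c2O[C@@H]1c1ccccc1OC | intermediate (not isolated)
12 | 3-hydroxy-5,7,8-trimethoxy-2-(2-methoxyphenyl)chroman-4-one (racemic, 2,3-trans drawn) | COc1ccccc1[C@H]1Oc2c(OC)c(OC)cc(OC)c2C(=O)[C@@H]1O | intermediate
13 | 3-hydroxy-5,7,8-trimethoxy-2-(2-methoxyphenyl)-4H-chromen-4-one | COc1ccccc1-c1oc2c(OC)c(OC)cc(OC)c2c(=O)c1O | intermediate
14 | 3,5,7,8-tetramethoxy-2-(2-methoxyphenyl)-4H-chromen-4-one | COc1ccccc1-c1oc2c(OC)c(OC)cc(OC)c2c(=O)c1OC | intermediate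
15 | 5-hydroxy-3,7,8-trimethoxy-2-(2-methoxyphenyl)-4H-chromen-4-one | COc1ccccc1-c1oc2c(OC)c(OC)cc(O)c2c(=O)c1OC | target

**Step count**

Total steps: 9. Longest linear sequence: 8 steps (1 → 15 through steps 1, 2, 4, 5, 6, 7, 8 and 9); step 3 is the convergent branch.

**Steps most likely to fail, with fallbacks**

Step 5. The Breslow intermediate may form too slowly at the hindered, electron-rich 2,6-dioxygenated aldehyde, so that base-mediated enolisation at the tether carbon (aldol addition onto the aldehyde or loss of the aryloxide) consumes 9 first. The fallback builds the pyranone ring by classical acylation chemistry; it sets out from 1 and comes back to the route at 14. Friedel–Crafts acylation of 1 with methoxyacetyl chloride and AlCl3 (Et2O/CH2Cl2, 0 °C → rt), with cleavage of the methoxy group ortho to the new ketone, should give 1-(2-hydroxy-3,4,6-trimethoxyphenyl)-2-methoxyethan-1-one F1. O-Acylation with 2-methoxybenzoyl chloride in pyridine should give 2-(methoxyacetyl)-3,5,6-trimethoxyphenyl 2-methoxybenzoate F2. Baker–Venkataraman rearrangement (KOH, pyridine, 50 °C) should give 1-(2-hydroxy-3,4,6-trimethoxyphenyl)-2-methoxy-3-(2-methoxyphenyl)propane-1,3-dione F3, and cyclodehydration (cat. H2SO4, AcOH, 100 °C) should give 14, which carries the C3 oxygen already as its methyl ether.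

Step 4. Deprotonation of the C–H acidic chloro keto ester 8 by the carbonate or the phenoxide may outrun substitution, and the product may close by aldol addition onto its own aldehyde. The fallback makes the ether with a non-acidic electrophile and raises the oxidation level afterwards; it sets out from 5 and 4 and comes back to the route at 9. Darzens condensation of 5 with tert-butyl chloroacetate (KOt-Bu, THF, −20 °C → rt) should give tert-butyl trans-3-(2-methoxyphenyl)oxirane-2-carboxylate F4. Opening of the epoxide at its benzylic carbon by the phenoxide of 4 (Cs2CO3, DMF, 60 °C) should give tert-butyl 3-(2-formyl-3,5,6-trimethoxyphenoxy)-2-hydroxy-3-(2-methoxyphenyl)propanoate F5. Dess–Martin oxidation of the secondary alcohol (CH2Cl2, rt), which leaves the aryl aldehyde untouched, should give 9.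

Step 9. Discrimination between the two methoxy groups that flank the carbonyl (C5 and C3) may be incomplete, or cleavage may run on to further ethers. The fallback moves the selectivity problem from ether cleavage to alkylation; it sets out from 13 and comes back to the route at 15. With no 3-methoxy group present, 5-O-demethylation of 13 (AlCl3, MeCN, rt → 50 °C) should give 3,5-dihydroxy-7,8-dimethoxy-2-(2-methoxyphenyl)-4H-chromen-4-one F6. Methylation with one equivalent of dimethyl sulfate (K2CO3, acetone, rt) should then take the more acidic 3-OH and leave the strongly hydrogen-bonded 5-OH, giving 15.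

**Further compounds**

F1 | step 5 | 1-(2-hydroxy-3,4,6-trimethoxyphenyl)-2-methoxyethan-1-one | COCC(=O)c1c(OC)cc(OC)c(OC)c1O
F2 | step 5 | 2-(methoxyacetyl)-3,5,6-trimethoxyphenyl 2-methoxybenzoate | COCC(=O)c1c(OC)cc(OC)c(OC)c1OC(=O)c1ccccc1OC
F3 | step 5 | 1-(2-hydroxy-3,4,6-trimethoxyphenyl)-2-methoxy-3-(2-methoxyphenyl)propane-1,3-dione (racemic) | COC(C(=O)c1ccccc1OC)C(=O)c1c(OC)cc(OC)c(OC)c1O
F4 | step 4 | tert-butyl trans-3-(2-methoxyphenyl)oxirane-2-carboxylate (racemic, one enantiomer drawn) | CC(C)(C)OC(=O)[C@@H]1O[C@H]1c1ccccc1OC
F5 | step 4 | tert-butyl 3-(2-formyl-3,5,6-trimethoxyphenoxy)-2-hydroxy-3-(2-methoxyphenyl)propanoate (racemic, one enantiomer drawn) | CC(C)(C)OC(=O)[C@H](O)[C@H](Oc1c(OC)c(OC)cc(OC)c1C=O)c1ccccc1OC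
F6 | step 9 | 3,5-dihydroxy-7,8-dimethoxy-2-(2-methoxyphenyl)-4H-chromen-4-one | COc1ccccc1-c1oc2c(OC)c(OC)cc(O)c2c(=O)c1O
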